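The route rests on cutting ring B between C9 (ring CH2) and C10, the quaternary carbon that carries methyl and formamide nitrogen. C10 is an α-tertiary amine carbon, so it is made as the carbon terminus of a 2-azaallyl anion: the N-benzhydryl ketimine of a C10 methyl ketone is deprotonated and alkylated by a C9 chloride (6-exo-tet), closing ring B and fixing the nitrogen-bearing stereocentre in one operation. The precursor is a cis-1,2-disubstituted 4-methylcyclohexene (ring A) from an intermolecular Diels–Alder reaction, with acetyl on C1 and, on C6, a chloroethyl-bearing C7 side chain whose oxolane was built from geraniol by two asymmetric epoxidations.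

Key step: step 10

Numbering used below: ring A = C1–C6 (C4 bears the methyl, C4=C5); ring B = C1, C6, C7, C8, C9, C10 (C10 bears methyl and nitrogen); oxolane = O, C11, C12, C13, C14; C15 = the CMe2N carbon.
Remark: the D-fructose-derived Shi ketone is taken to give the (R)-epoxide from R–CH=CMe2 alkenes, so its L-fructose-derived enantiomer is used in step 3.

Step 1
Reactants: 1 geraniol
Product: 2 (2S,3S)-2,3-epoxygeraniol
Conditions: Ti(OiPr)4 (5 mol %), L-(+)-diethyl tartrate (6 mol %), t-BuOOH, 4 Å MS, CH2Cl2, −20 °C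
Reagents that add atoms: tert-butyl hydroperoxide, CC(C)(C)OO
Why: Katsuki–Sharpless asymmetric epoxidation touches only the allylic alkene, and L-(+)-tartrate should give the (2S,3S)-epoxide, which fixes C11 and prepares C7.

Step 2
Reactants: 2 (2S,3S)-2,3-epoxygeraniol
Product: 3 (2R,3S)-2-ethenyl-3,7-dimethyloct-6-ene-1,3-diol
Conditions: CH2=CHMgBr (3 equiv), CuI (10 mol %), THF/Et2O, −30 → 0 °C; aq NH4Cl
Reagents that add atoms: vinylmagnesium bromide, C=C[Mg]Br
Why: Copper-catalysed SN2 opening of the 2,3-epoxy alcohol at the less hindered secondary carbon (anti attack, inversion) should set C7 and leave the tertiary C11–O centre untouched.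

Step 3
Reactants: 3 (2R,3S)-2-ethenyl-3,7-dimethyloct-6-ene-1,3-diol
Product: 5 (2R)-2-[(2S,5R)-5-(2-hydroxypropan-2-yl)-2-methyloxolan-2-yl]but-3-en-1-ol, via epoxy diol 4 (not isolated)
Conditions: L-fructose-derived Shi ketone (30 mol %), Oxone (2KHSO5·KHSO4·K2SO4), K2CO3, Bu4NHSO4, MeCN/CH2(OMe)2/aq Na2B4O7 buffer, 0 °C; then camphorsulfonic acid (10 mol %), CH2Cl2, 0 °C
Reagents that add atoms: potassium peroxymonosulfate (from Oxone), [K+].[O-]S(=O)(=O)OO
Why: Shi asymmetric epoxidation should attack only the electron-rich trisubstituted alkene under catalyst control (S epoxide 4), and acid-catalysed 5-exo-tet opening by the tertiary C11 hydroxyl at the secondary epoxide carbon with inversion sets C14 (R) and the cis-2,5 oxolane.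

Step 4
Reactants: 5 (2R)-2-[(2S,5R)-5-(2-hydroxypropan-2-yl)-2-methyloxolan-2-yl]but-3-en-1-ol
Product: 7 (2R)-4-chloro-2-[(2S,5R)-5-(2-hydroxypropan-2-yl)-2-methyloxolan-2-yl]butan-1-ol, via alkylzirconocene 6 (not isolated)
Conditions: Cp2Zr(H)Cl (3.5 equiv), THF, 25 °C; then N-chlorosuccinimide, 0 °C
Reagents that add atoms: N-chlorosuccinimide, O=C1CCC(=O)N1Cl
Why: Schwartz hydrozirconation should place zirconium on the terminal carbon (C9) of the only alkene once both hydroxyls are taken up as zirconium alkoxides, and electrophilic chlorination of the C–Zr bond gives the primary chloride.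

Step 5
Reactants: 7 (2R)-4-chloro-2-[(2S,5R)-5-(2-hydroxypropan-2-yl)-2-methyloxolan-2-yl]butan-1-ol
Product: 9 (3E,5R)-7-chloro-5-[(2S,5R)-5-(2-hydroxypropan-2-yl)-2-methyloxolan-2-yl]hept-3-en-2-one, via aldehyde 8 (not isolated)
Conditions: Dess–Martin periodinane, CH2Cl2, 0 → 25 °C; then Ph3P=CHC(O)CH3, 25 → 40 °C
Reagents that add atoms: 1-(triphenyl-λ5-phosphanylidene)propan-2-one, CC(=O)C=P(c1ccccc1)(c1ccccc1)c1ccccc1
Why: Dess–Martin oxidation of the primary alcohol beside the tertiary one, then Wittig olefination with a stabilised ylide under neutral conditions, should give the E-enone without epimerising C7 or opening the β-alkoxy aldehyde.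

Step 6
Reactants: 9 (3E,5R)-7-chloro-5-[(2S,5R)-5-(2-hydroxypropan-2-yl)-2-methyloxolan-2-yl]hept-3-en-2-one
Product: 10 (3E,5R)-7-chloro-5-[(2S,5R)-2-methyl-5-(prop-1-en-2-yl)oxolan-2-yl]hept-3-en-2-one
Conditions: Burgess reagent (MeO2CN−SO2N+Et3), benzene, 50 °C
Reagents that add atoms: none
Why: Burgess dehydration (syn-elimination through the sulfamate ester) of the tertiary alcohol should give the isopropenyl group, the six methyl hydrogens being favoured over the single ring-bound C14–H.

Step 7
Reactants: 10 (3E,5R)-7-chloro-5-[(2S,5R)-2-methyl-5-(prop-1-en-2-yl)oxolan-2-yl]hept-3-en-2-one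
Product: 11 (2S,5R)-2-[(3R,4E)-1-chloro-6-methylhepta-4,6-dien-3-yl]-2-methyl-5-(prop-1-en-2-yl)oxolane
Conditions: Ph3PCH3Br, KOtBu, THF, 0 °C
Reagents that add atoms: methyltriphenylphosphonium bromide, C[P+](c1ccccc1)(c1ccccc1)c1ccccc1.[Br-]
Why: Wittig methylenation of the methyl ketone turns the enone into the 2-methyl-1,3-diene needed for ring A, addition to the carbonyl being expected to outrun deprotonation at C7.

Step 8
Reactants: 11 (2S,5R)-2-[(3R,4E)-1-chloro-6-methylhepta-4,6-dien-3-yl]-2-methyl-5-(prop-1-en-2-yl)oxolane; 12 but-3-en-2-one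
Product: 13 1-[(1S,2S)-2-{(1R)-3-chloro-1-[(2S,5R)-2-methyl-5-(prop-1-en-2-yl)oxolan-2-yl]propyl}-4-methylcyclohex-3-en-1-yl]ethan-1-one
Conditions: EtAlCl2 (20 mol %), CH2Cl2, −78 → −40 °C
Reagents that add atoms: none
Why: Lewis-acid-catalysed Diels–Alder reaction in which the 1-alkyl and 3-methyl groups of the diene both direct the acetyl-bearing carbon to C1 (ortho/para rule), the endo transition state gives the cis C1/C6 pair, and the dienophile should add anti to the quaternary C11 in the conformer with C7–H eclipsing the diene (A(1,3) strain), which sets C6 and C1 relative to C7.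

Step 9
Reactants: 13 1-[(1S,2S)-2-{(1R)-3-chloro-1-[(2S,5R)-2-methyl-5-(prop-1-en-2-yl)oxolan-2-yl]propyl}-4-methylcyclohex-3-en-1-yl]ethan-1-one; 14 benzhydrylamine (1,1-diphenylmethanamine)
Product: 15 N-benzhydryl ketimine of 13, N-(diphenylmethyl)-1-[(1S,2R)-2-{(1R)-3-chloro-1-[(2S,5R)-2-methyl-5-(prop-1-en-2-yl)oxolan-2-yl]propyl}-4-methylcyclohex-3-en-1-yl]ethan-1-imine
Conditions: Ti(OEt)4 (2 equiv), THF, 40 °C
Reagents that add atoms: none
Why: Titanium-alkoxide-mediated condensation of the ketone with the primary amine should give the ketimine under non-acidic conditions chosen to keep the epimerisable C1 centre cis.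

Step 10
Reactants: 15 N-benzhydryl ketimine of 13
Product: 17 (1R,4R,4aR,8aS)-N-(diphenylmethylidene)-1,6-dimethyl-4-[(2S,5R)-2-methyl-5-(prop-1-en-2-yl)oxolan-2-yl]-1,2,3,4,4a,7,8,8a-octahydronaphthalen-1-amine, via potassium 2-azaallyl anion 16 (not isolated)
Conditions: KN(SiMe3)2 (1.2 equiv), THF, −78 °C; then DMPU, −78 → 25 °C
Reagents that add atoms: none
Why: Proposed new method: KN(SiMe3)2 removes the doubly benzylic N–CH proton of 15 to give the 1,1-diphenyl-2-azaallyl anion 16, whose charge is shared between the diphenyl carbon and C10, so the former ketone carbon C10 becomes a nucleophile (imine umpolung) and displaces chloride at C9 by SN2. The closest known reaction types are the C-alkylation of benzophenone-imine-derived 2-azaallyl anions with alkyl halides and the umpolung additions of ketimines through 2-azaallyl anions; new here is the intramolecular alkylation at a dialkyl-substituted terminus to make an α-tertiary amine. Ring B closes in the 6-exo-tet mode, whereas attack through the diphenyl carbon would need an eight-membered ring and alkylation through the C10-methyl aza-enolate a seven-membered one. C10 is set in a chair-like transition state with the C7 oxolanyl group equatorial and ring A cis-fused, in which the long N=CPh2 arm (trans to C1 across the C10–N bond) takes the pseudo-equatorial site away from the incoming C8–C9 tether and the small methyl the pseudo-axial one, which should give 10R (nitrogen trans to H1). The step needs C- over N-alkylation, substitution over E2 and retention of the cis C1/C6 relationship; the soft delocalised anion, the primary chloride, the absence of any other acidic site after the early dehydration and the much lower acidity of C1–H than of the benzhydryl C–H secure this.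

Step 11
Reactants: 17 ring-B-closed benzophenone imine
Product: 18 (1R,4R,4aR,8aS)-4-[(2S,5R)-5-(2-azidopropan-2-yl)-2-methyloxolan-2-yl]-N-(diphenylmethylidene)-1,6-dimethyl-1,2,3,4,4a,7,8,8a-octahydronaphthalen-1-amine
Conditions: Co(BF4)2·6H2O (6 mol %), potassium 2-[(3,5-di-tert-butyl-2-hydroxybenzylidene)amino]-2,2-diphenylacetate (6 mol %), TsN3, PhSiH3, t-BuOOH (30 mol %), EtOH, 25 °C
Reagents that add atoms: 4-methylbenzenesulfonyl azide, Cc1ccc(cc1)S(=O)(=O)N=[N+]=[N-]
Why: Mukaiyama-type hydroazidation (Carreira conditions): the cobalt hydride should transfer a hydrogen atom to the 1,1-disubstituted alkene faster than to the hindered trisubstituted ring alkene, and the tertiary C15 radical is trapped by the sulfonyl azide (Markovnikov); C15 is not stereogenic.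

Step 12
Reactants: 18 C15 azide
Product: 20 (1R,4R,4aR,8aS)-4-[(2S,5R)-5-(2-aminopropan-2-yl)-2-methyloxolan-2-yl]-1,6-dimethyl-1,2,3,4,4a,7,8,8a-octahydronaphthalen-1-amine, via iminophosphorane 19 (not isolated)
Conditions: PMe3, THF/H2O, 25 → 50 °C; then 1 M HCl, 25 °C; NaOH work-up
Reagents that add atoms: none
Why: Staudinger reduction of the tertiary azide to the iminophosphorane, after which aqueous acid should hydrolyse both the iminophosphorane and the benzophenone Schiff base and free the two primary amines without touching the alkene.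

Step 13
Reactants: 20 diamine
Product: 21 N-[(1R,4R,4aR,8aS)-4-[(2S,5R)-5-(2-formamidopropan-2-yl)-2-methyloxolan-2-yl]-1,6-dimethyl-1,2,3,4,4a,7,8,8a-octahydronaphthalen-1-yl]formamide (CNP0173819.1)
Conditions: acetic formic anhydride (preformed, 3 equiv), pyridine, CH2Cl2, 0 → 25 °C
Reagents that add atoms: acetic formic anhydride, CC(=O)OC=O
Why: N-Formylation of both hindered primary amines with the mixed anhydride, which transfers the formyl group selectively, should give the bis-formamide.

Compound list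
1 | geraniol, (2E)-3,7-dimethylocta-2,6-dien-1-ol | CC(C)=CCC/C(C)=C/CO | starting material
2 | (2S,3S)-2,3-epoxygeraniol | OC[C@@H]1O[C@@]1(C)CCC=C(C)C | intermediate
3 | (2R,3S)-2-ethenyl-3,7-dimethyloct-6-ene-1,3-diol | OC[C@@H](C=C)[C@@](C)(O)CCC=C(C)C | intermediate
4 | (2R,3S)-5-[(2S)-3,3-dimethyloxiran-2-yl]-2-ethenyl-3-methylpentane-1,3-diol | OC[C@@H](C=C)[C@@](C)(O)CC[C@@H]1OC1(C)C | intermediate
5 | (2R)-2-[(2S,5R)-5-(2-hydroxypropan-2-yl)-2-methyloxolan-2-yl]but-3-en-1-ol | OC[C@@H](C=C)[C@]1(C)CC[C@H](C(C)(C)O)O1 | intermediate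
6 | C9 alkylzirconocene chloride of 5, both hydroxyls bound as zirconocene chloride alkoxides | Cl[Zr](C1C=CC=C1)(C1C=CC=C1)OC[C@@H](CC[Zr](Cl)(C1C=CC=C1)C1C=CC=C1)[C@]1(C)CC[C@H](C(C)(C)O[Zr](Cl)(C2C=CC=C2)C2C=CC=C2)O1 | intermediate
7 | (2R)-4-chloro-2-[(2S,5R)-5-(2-hydroxypropan-2-yl)-2-methyloxolan-2-yl]butan-1-ol | OC[C@@H](CCCl)[C@]1(C)CC[C@H](C(C)(C)O)O1 | intermediate
8 | (2S)-4-chloro-2-[(2S,5R)-5-(2-hydroxypropan-2-yl)-2-methyloxolan-2-yl]butanal | O=C[C@@H](CCCl)[C@]1(C)CC[C@H](C(C)(C)O)O1 | intermediate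
9 | (3E,5R)-7-chloro-5-[(2S,5R)-5-(2-hydroxypropan-2-yl)-2-methyloxolan-2-yl]hept-3-en-2-one | CC(=O)/C=C/[C@@H](CCCl)[C@]1(C)CC[C@H](C(C)(C)O)O1 | intermediate
10 | (3E,5R)-7-chloro-5-[(2S,5R)-2-methyl-5-(prop-1-en-2-yl)oxolan-2-yl]hept-3-en-2-one | CC(=O)/C=C/[C@@H](CCCl)[C@]1(C)CC[C@H](C(C)=C)O1 | intermediate
11 | (2S,5R)-2-[(3R,4E)-1-chloro-6-methylhepta-4,6-dien-3-yl]-2-methyl-5-(prop-1-en-2-yl)oxolane | C=C(C)/C=C/[C@@H](CCCl)[C@]1(C)CC[C@H](C(C)=C)O1 | intermediate
12 | but-3-en-2-one (methyl vinyl ketone) | CC(=O)C=C | starting material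
13 | 1-[(1S,2S)-2-{(1R)-3-chloro-1-[(2S,5R)-2-methyl-5-(prop-1-en-2-yl)oxolan-2-yl]propyl}-4-methylcyclohex-3-en-1-yl]ethan-1-one (cis ring A ketone) | CC(=O)[C@H]1CCC(C)=C[C@H]1[C@@H](CCCl)[C@]2(C)CC[C@H](C(C)=C)O2 | intermediate
14 | benzhydrylamine, 1,1-diphenylmethanamine | NC(c1ccccc1)c1ccccc1 | starting material
15 | N-benzhydryl ketimine of 13 (configuration of 13 unchanged) | CC(=NC(c1ccccc1)c1ccccc1)[C@H]1CCC(C)=C[C@H]1[C@@H](CCCl)[C@]2(C)CC[C@H](C(C)=C)O2 | intermediate
16 | potassium 1,1-diphenyl-2-azaallyl anion of 15 | CC(=N[C-](c1ccccc1)c1ccccc1)[C@H]1CCC(C)=C[C@H]1[C@@H](CCCl)[C@]2(C)CC[C@H](C(C)=C)O2.[K+] | intermediate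
17 | (1R,4R,4aR,8aS)-N-(diphenylmethylidene)-1,6-dimethyl-4-[(2S,5R)-2-methyl-5-(prop-1-en-2-yl)oxolan-2-yl]-1,2,3,4,4a,7,8,8a-octahydronaphthalen-1-amine | CC1=C[C@H]2[C@H]([C@]3(C)CC[C@H](C(C)=C)O3)CC[C@@](C)(N=C(c4ccccc4)c4ccccc4)[C@H]2CC1 | intermediate
18 | C15 azide of 17, (1R,4R,4aR,8aS)-4-[(2S,5R)-5-(2-azidopropan-2-yl)-2-methyloxolan-2-yl]-N-(diphenylmethylidene)-1,6-dimethyl-1,2,3,4,4a,7,8,8a-octahydronaphthalen-1-amine | CC1=C[C@H]2[C@H]([C@]3(C)CC[C@H](C(C)(C)N=[N+]=[N-])O3)CC[C@@](C)(N=C(c4ccccc4)c4ccccc4)[C@H]2CC1 | intermediate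
19 | C15 trimethyliminophosphorane of 18 (N=PMe3 in place of N3) | CC1=C[C@H]2[C@H]([C@]3(C)CC[C@H](C(C)(C)N=P(C)(C)C)O3)CC[C@@](C)(N=C(c4ccccc4)c4ccccc4)[C@H]2CC1 | intermediate
20 | (1R,4R,4aR,8aS)-4-[(2S,5R)-5-(2-aminopropan-2-yl)-2-methyloxolan-2-yl]-1,6-dimethyl-1,2,3,4,4a,7,8,8a-octahydronaphthalen-1-amine | CC1=C[C@H]2[C@H]([C@]3(C)CC[C@H](C(C)(C)N)O3)CC[C@@](C)(N)[C@H]2CC1 | intermediate
21 | N-[(1R,4R,4aR,8aS)-4-[(2S,5R)-5-(2-formamidopropan-2-yl)-2-methyloxolan-2-yl]-1,6-dimethyl-1,2,3,4,4a,7,8,8a-octahydronaphthalen-1-yl]formamide | CC1=C[C@H]2[C@H]([C@]3(C)CC[C@H](C(C)(C)NC=O)O3)CC[C@@](C)(NC=O)[C@H]2CC1 | target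

Total step count: 13 steps.
Longest linear sequence: 13 steps (from geraniol 1).

Steps most likely to fail

Step 10 (Proposed new method). What may go wrong: proton transfer or E2 elimination may outpace C-alkylation of the 2-azaallyl anion, or the two faces of C10 may not be told apart well. Fallback, by radical addition to a C=N acceptor (known chemistry): it sets out from 13. Condensation with O-benzylhydroxylamine hydrochloride in pyridine gives the O-benzyl oxime ether F1. Finkelstein exchange (NaI, acetone) gives the iodide F2. Bu3SnH with AIBN (benzene, 80 °C, slow addition) generates the C9 radical, which closes ring B by 6-exo-trig addition to the oxime carbon C10 and gives the N-benzyloxy amine F3; this closure has to compete with 5-exo attack of the same radical on C5. Zn in AcOH cleaves the N–O bond to the primary amine F4. Transimination with benzophenone imine (Ph2C=NH, CH2Cl2, 25 °C) comes back to the route at 17.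

Step 8. What may go wrong: poor facial selectivity, if the C7 centre does not steer the dienophile well enough, or erosion of the endo preference. Fallback, by catalyst control through iminium activation followed by adjustment of the C1 side chain: it sets out from 11. An organocatalytic Diels–Alder reaction with acrolein and 5-benzyl-2,2,3-trimethylimidazolidin-4-one hydrochloride (the enantiomer matched to the C7 bias; MeCN/H2O, 0 °C) gives the cis aldehyde F5. MeMgBr (THF, −78 °C) gives the secondary alcohol F6, whose carbinol configuration is of no consequence. Dess–Martin oxidation comes back to the route at 13.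

Step 11. What may go wrong: incomplete chemoselectivity, with hydrogen-atom transfer also to the C4=C5 alkene, or attack of the silane/ethanol medium on the Schiff base. Fallback, by polar Markovnikov azidation through a mercurinium ion, which is known to prefer 1,1-disubstituted over trisubstituted ring alkenes: it sets out from 17. Transimination with hydroxylamine hydrochloride frees the amine F4, which is formylated in the same flask with acetic formic anhydride to the formamide F7. Azidomercuration (Hg(OAc)2, NaN3, THF/H2O) gives the β-azido alkylmercury acetate F8 (not isolated), which NaBH4/NaOH demercurates to the tertiary azide F9. Staudinger reduction (PMe3, THF/H2O) gives the amino formamide F10, and formylation with acetic formic anhydride comes back to the route at 21.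

Further compounds
F1 | step 10 | O-benzyl oxime ether of ketone 13 | CC(=NOCc1ccccc1)[C@H]1CCC(C)=C[C@H]1[C@@H](CCCl)[C@]2(C)CC[C@H](C(C)=C)O2
F2 | step 10 | iodide analogue of F1 (C9–I) | CC(=NOCc1ccccc1)[C@H]1CCC(C)=C[C@H]1[C@@H](CCI)[C@]2(C)CC[C@H](C(C)=C)O2
F3 | step 10 | ring-B-closed N-(benzyloxy)amine at C10 | CC1=C[C@H]2[C@H]([C@]3(C)CC[C@H](C(C)=C)O3)CC[C@@](C)(NOCc4ccccc4)[C@H]2CC1
F4 | step 10 | (1R,4R,4aR,8aS)-1,6-dimethyl-4-[(2S,5R)-2-methyl-5-(prop-1-en-2-yl)oxolan-2-yl]-1,2,3,4,4a,7,8,8a-octahydronaphthalen-1-amine | CC1=C[C@H]2[C@H]([C@]3(C)CC[C@H](C(C)=C)O3)CC[C@@](C)(N)[C@H]2CC1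
F5 | step 8 | cis aldehyde, formyl in place of the acetyl group of 13 | O=C[C@H]1CCC(C)=C[C@H]1[C@@H](CCCl)[C@]2(C)CC[C@H](C(C)=C)O2
F6 | step 8 | secondary alcohol, 1-hydroxyethyl in place of the acetyl group of 13 | CC(O)[C@H]1CCC(C)=C[C@H]1[C@@H](CCCl)[C@]2(C)CC[C@H](C(C)=C)O2
F7 | step 11 | N-formyl derivative of F4 | CC1=C[C@H]2[C@H]([C@]3(C)CC[C@H](C(C)=C)O3)CC[C@@](C)(NC=O)[C@H]2CC1
F8 | step 11 | β-azido alkylmercury acetate from F7 (C15 azide, CH2HgOAc) | CC1=C[C@H]2[C@H]([C@]3(C)CC[C@H](C(C)(C[Hg]OC(C)=O)N=[N+]=[N-])O3)CC[C@@](C)(NC=O)[C@H]2CC1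
F9 | step 11 | C15 azide with C10 formamide | CC1=C[C@H]2[C@H]([C@]3(C)CC[C@H](C(C)(C)N=[N+]=[N-])O3)CC[C@@](C)(NC=O)[C@H]2CC1
F10 | step 11 | C15 amine with C10 formamide | CC1=C[C@H]2[C@H]([C@]3(C)CC[C@H](C(C)(C)N)O3)CC[C@@](C)(NC=O)[C@H]2CC1
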